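**Retrosynthetic overview**

1. Numbering: O1, C2 (syringyl ring A), C3 (CH2OH), O4, C4a, C5 (OMe), C6, C7 (propenol), C8, C8a; the benzo ring is ring B. The strategy rests on O1 sitting on C8a directly beside the unsubstituted C8–H of ring B. The O1–C8a bond together with that hydrogen is taken back to addition of the C2 alkoxide across a C8≡C8a aryne, with the leaving bromine on C8 (from 6-bromovanillin).
2. The C7 propenol comes from the enoate (i-Bu2AlH), this from the C7 aldehyde (Wittig), and this from the C7 silyloxymethyl group carried through the aryne step.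
3. The aryne precursor is the threo (1S,2S) aryl ether alcohol, made by an Evans syn aldol of the (R)-oxazolidinone aryloxyacetyl imide (O4–C4a is the vanillin phenol oxygen) with MOM-protected syringaldehyde, then LiBH4 and primary silylation.
4. Rings A and B are bought; the dioxane ring is the only ring formed (step 10).

Key step: step 10

Assumption: the Z boron enolate of the aryloxyacetyl imide is taken to follow the usual Evans syn sense known for alkoxyacetyl imides; 6-bromovanillin and (R)-4-benzyl-1,3-oxazolidin-2-one are taken as commercial.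

Triisopropylsilyl (TIPS) is used for both silyl ethers because it resists transfer to a neighbouring alkoxide or aryllithium under the strongly basic key step. Locants in the benzodioxane names follow the numbering above.

**Route**

Step 1
Reactants: 1 6-bromovanillin; 2 methyl bromoacetate
Product: 3 methyl 2-(5-bromo-4-formyl-2-methoxyphenoxy)acetate
Conditions: K2CO3, DMF, rt → 50 °C
Reagents that add atoms: none
Why: Williamson ether synthesis, in which the phenoxide of 1 (acidified by the para formyl group) displaces bromide from the activated α-bromo ester by SN2.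

Step 2
Reactants: 3 methyl 2-(5-bromo-4-formyl-2-methoxyphenoxy)acetate
Product: 4 methyl 2-[5-bromo-4-(hydroxymethyl)-2-methoxyphenoxy]acetate
Conditions: NaBH4 (0.5 equiv), THF/MeOH, 0 °C, short reaction time
Reagents that add atoms: none
Why: Chemoselective borohydride reduction, since at 0 °C NaBH4 reduces the aryl aldehyde much faster than the methyl ester and does not touch the aryl bromide.

Step 3
Reactants: 4 methyl 2-[5-bromo-4-(hydroxymethyl)-2-methoxyphenoxy]acetate
Product: 5 methyl 2-[5-bromo-2-methoxy-4-({[tri(propan-2-yl)silyl]oxy}methyl)phenoxy]acetate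
Conditions: TIPSCl, imidazole, DMF, rt
Reagents that add atoms: chlorotri(propan-2-yl)silane, CC(C)[Si](Cl)(C(C)C)C(C)C
Why: Imidazole-promoted silylation of the only hydroxyl; TIPS is preferred to a smaller silyl group because it should not migrate from oxygen to a neighbouring aryllithium in step 10.

Step 4
Reactants: 5 methyl 2-[5-bromo-2-methoxy-4-({[tri(propan-2-yl)silyl]oxy}methyl)phenoxy]acetate
Product: 6 2-[5-bromo-2-methoxy-4-({[tri(propan-2-yl)silyl]oxy}methyl)phenoxy]acetic acid
Conditions: LiOH·H2O, THF/H2O, 0 °C → rt; then 1 M HCl to pH 3, 0 °C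
Reagents that add atoms: lithium hydroxide, [Li+].[OH-]
Why: Saponification (base-mediated acyl substitution) of the activated aryloxyacetate; the benzylic TIPS ether and the aryl bromide should survive cold LiOH and brief acidification.

Step 5
Reactants: 6 2-[5-bromo-2-methoxy-4-({[tri(propan-2-yl)silyl]oxy}methyl)phenoxy]acetic acid; 7 (R)-4-benzyl-1,3-oxazolidin-2-one
Product: 9 (4R)-4-benzyl-3-{[5-bromo-2-methoxy-4-({[tri(propan-2-yl)silyl]oxy}methyl)phenoxy]acetyl}-1,3-oxazolidin-2-one, via pivalic mixed anhydride 8 (not isolated)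
Conditions: pivaloyl chloride, Et3N, THF, −20 °C; then 7, LiCl, −20 °C → rt
Reagents that add atoms: none
Why: N-acylation of the oxazolidinone by the mixed-anhydride method, in which the hindered pivaloyl carbonyl of 8 steers the LiCl-activated oxazolidinone to the aryloxyacetyl carbonyl.

Step 6
Reactants: 10 syringaldehyde
Product: 11 3,5-dimethoxy-4-(methoxymethoxy)benzaldehyde
Conditions: MOMCl, i-Pr2NEt, CH2Cl2, 0 °C → rt
Reagents that add atoms: chloromethyl methyl ether, COCCl
Why: O-alkylation of the phenol to a methoxymethyl acetal, a protecting group that should tolerate the boron Lewis acid, hydride, amide base, fluoride and MnO2 steps that follow.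

Step 7
Reactants: 9 (4R)-4-benzyl-3-{[5-bromo-2-methoxy-4-({[tri(propan-2-yl)silyl]oxy}methyl)phenoxy]acetyl}-1,3-oxazolidin-2-one; 11 3,5-dimethoxy-4-(methoxymethoxy)benzaldehyde
Product: 14 (4R)-4-benzyl-3-{(2R,3S)-2-[5-bromo-2-methoxy-4-({[tri(propan-2-yl)silyl]oxy}methyl)phenoxy]-3-[3,5-dimethoxy-4-(methoxymethoxy)phenyl]-3-hydroxypropanoyl}-1,3-oxazolidin-2-one, via Z dibutylboron enolate 12 (not isolated), via dibutylboron aldolate 13 (not isolated)
Conditions: Bu2BOTf, i-Pr2NEt, CH2Cl2, −78 → 0 °C; then 11, −78 → 0 °C; pH 7 phosphate buffer, MeOH, 30% H2O2, 0 °C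
Reagents that add atoms: none
Why: Evans syn aldol reaction, in which the Z boron enolate 12 reacts through a closed Zimmerman–Traxler chair on the enolate face remote from the benzyl group of the (R)-auxiliary; this should set the aryloxy-bearing carbon as R and the carbinol carbon as S (syn, the threo series), and the oxidative work-up cleaves the boron aldolate 13.

Step 8
Reactants: 14 the syn aldol adduct
Product: 15 (1S,2S)-2-[5-bromo-2-methoxy-4-({[tri(propan-2-yl)silyl]oxy}methyl)phenoxy]-1-[3,5-dimethoxy-4-(methoxymethoxy)phenyl]propane-1,3-diol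
Conditions: LiBH4, THF, MeOH (1.5 equiv), 0 °C
Reagents that add atoms: none
Why: Reductive cleavage of the N-acyl oxazolidinone by LiBH4 (hydride attack on the lithium-chelated exocyclic carbonyl), which frees the primary alcohol without touching either stereocentre and returns the auxiliary.

Step 9
Reactants: 15 the threo 1,3-diol
Product: 16 (1S,2S)-2-[5-bromo-2-methoxy-4-({[tri(propan-2-yl)silyl]oxy}methyl)phenoxy]-1-[3,5-dimethoxy-4-(methoxymethoxy)phenyl]-3-{[tri(propan-2-yl)silyl]oxy}propan-1-ol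
Conditions: TIPSCl (1.1 equiv), imidazole, CH2Cl2, 0 °C → rt
Reagents that add atoms: chlorotri(propan-2-yl)silane, CC(C)[Si](Cl)(C(C)C)C(C)C
Why: Sterically controlled silylation, in which the bulky chlorosilane should react only at the primary hydroxyl; this oxygen must be blocked because its alkoxide could also close a six-membered ring onto the aryne.

Step 10
Reactants: 16 the threo bromoaryl ether alcohol
Product: 20 (2S,3S)-2-[3,5-dimethoxy-4-(methoxymethoxy)phenyl]-5-methoxy-3,7-bis({[tri(propan-2-yl)silyl]oxy}methyl)-2,3-dihydro-1,4-benzodioxine, via C8a-lithiated lithium alkoxide 17 (not isolated), via lithium alkoxide of the C8–C8a aryne 18 (not isolated), via C8-lithiated benzodioxane 19 (not isolated)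
Conditions: lithium 2,2,6,6-tetramethylpiperidide (3.5 equiv, from n-BuLi and 2,2,6,6-tetramethylpiperidine), THF, −78 °C, then → 0 °C; sat. aq NH4Cl
Reagents that add atoms: none
Why: After the C2 hydroxyl is deprotonated, the amide base removes the only proton ortho to bromine (C8a–H, acidified by O4 and Br), the bromoaryllithium 17 loses LiBr on warming to give the C8≡C8a aryne 18, and the tethered alkoxide adds in the ring plane to C8a to form O1–C8a, leaving the C8 aryllithium 19 that is protonated by tetramethylpiperidine or on quench. The closest known reaction type is the base-induced aryne cyclisation of meta-haloaryl ethers and meta-haloarylalkanols bearing a tethered alkoxide, which gives benzo-fused cyclic ethers. The dioxane ring closes in a 6-exo-dig mode with respect to the aryne bond, the only mode the O4–C3–C2–O tether allows, because attack at C8 would require a meta-bridged seven-membered ring. No stereocentre is formed: the C–O bonds at C2 and C3 are not broken, so the threo (1S,2S) alcohol maps onto the trans (2S,3S) benzodioxane. The selectivity needed is site selectivity on the aryne (C8a against C8, which a free nucleophile would prefer on a 3-alkoxyaryne); it should be secured by the tether, by the hindered non-nucleophilic amide and by the bulky silyloxymethyl group on C7 that screens C8. The TIPS ether on the C3 side chain ensures that only the C2 oxygen can cyclise.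

Step 11
Reactants: 20 the bis-TIPS benzodioxane
Product: 21 [(2S,3S)-2-[3,5-dimethoxy-4-(methoxymethoxy)phenyl]-5-methoxy-2,3-dihydro-1,4-benzodioxine-3,7-diyl]dimethanol
Conditions: Bu4NF, THF, 0 °C → rt
Reagents that add atoms: none
Why: Fluoride-induced desilylation, which cleaves both Si–O bonds while the MOM ether and the benzodioxane are inert.

Step 12
Reactants: 21 the diol
Product: 22 (2S,3S)-2-[3,5-dimethoxy-4-(methoxymethoxy)phenyl]-3-(hydroxymethyl)-5-methoxy-2,3-dihydro-1,4-benzodioxine-7-carbaldehyde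
Conditions: activated MnO2 (excess), CH2Cl2, rt
Reagents that add atoms: none
Why: Chemoselective MnO2 oxidation, in which the electron-rich benzylic alcohol on C7 is oxidised on the oxide surface and the saturated primary alcohol on C3 is left alone.

Step 13
Reactants: 22 the C7 aldehyde; 23 methyl (triphenylphosphoranylidene)acetate
Product: 24 methyl (E)-3-[(2S,3S)-2-[3,5-dimethoxy-4-(methoxymethoxy)phenyl]-3-(hydroxymethyl)-5-methoxy-2,3-dihydro-1,4-benzodioxin-7-yl]prop-2-enoate
Conditions: toluene, 80 °C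
Reagents that add atoms: none
Why: Wittig olefination with a stabilised ylide, which should give the (E)-enoate under thermodynamic control of the oxaphosphetane and tolerates the free primary alcohol.

Step 14
Reactants: 24 the MOM-protected enoate
Product: 25 methyl (E)-3-[(2S,3S)-2-(4-hydroxy-3,5-dimethoxyphenyl)-3-(hydroxymethyl)-5-methoxy-2,3-dihydro-1,4-benzodioxin-7-yl]prop-2-enoate
Conditions: HCl (1.25 M in MeOH, few equiv), THF/MeOH, 0 °C → rt
Reagents that add atoms: none
Why: Acid-catalysed acetal cleavage (methanolysis of the aryl MOM ether), placed at the enoate stage because no acid-sensitive allylic alcohol is present yet; dilute acid at or below room temperature should leave the benzylic C2–O1 ether closed.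

Step 15
Reactants: 25 the phenolic enoate
Product: 26 4-[(2S,3S)-3-(hydroxymethyl)-7-[(E)-3-hydroxyprop-1-enyl]-5-methoxy-2,3-dihydro-1,4-benzodioxin-2-yl]-2,6-dimethoxyphenol (target)
Conditions: i-Bu2AlH (6 equiv), CH2Cl2/THF, −78 → −20 °C; aq potassium sodium tartrate (KNaC4H4O6)
Reagents that add atoms: none
Why: 1,2-Reduction of the α,β-unsaturated ester by excess i-Bu2AlH (the first equivalents are consumed by the phenol and the alcohol), which should give the (E)-allylic alcohol without conjugate reduction.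

**Compound list**

1 | 6-bromovanillin (2-bromo-4-hydroxy-5-methoxybenzaldehyde) | O=Cc1cc(OC)c(O)cc1Br | starting material
2 | methyl bromoacetate | COC(=O)CBr | starting material
3 | methyl 2-(5-bromo-4-formyl-2-methoxyphenoxy)acetate | COC(=O)COc1cc(Br)c(C=O)cc1OC | intermediate
4 | methyl 2-[5-bromo-4-(hydroxymethyl)-2-methoxyphenoxy]acetate | COC(=O)COc1cc(Br)c(CO)cc1OC | intermediate
5 | methyl 2-[5-bromo-2-methoxy-4-({[tri(propan-2-yl)silyl]oxy}methyl)phenoxy]acetate | COC(=O)COc1cc(Br)c(CO[Si](C(C)C)(C(C)C)C(C)C)cc1OC | intermediate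
6 | 2-[5-bromo-2-methoxy-4-({[tri(propan-2-yl)silyl]oxy}methyl)phenoxy]acetic acid | OC(=O)COc1cc(Br)c(CO[Si](C(C)C)(C(C)C)C(C)C)cc1OC | intermediate
7 | (R)-4-benzyl-1,3-oxazolidin-2-one | O=C1N[C@H](Cc2ccccc2)CO1 | starting material
8 | pivalic mixed anhydride of acid 6 | CC(C)(C)C(=O)OC(=O)COc1cc(Br)c(CO[Si](C(C)C)(C(C)C)C(C)C)cc1OC | intermediate (not isolated)
9 | (4R)-4-benzyl-3-{[5-bromo-2-methoxy-4-({[tri(propan-2-yl)silyl]oxy}methyl)phenoxy]acetyl}-1,3-oxazolidin-2-one | O=C(COc1cc(Br)c(CO[Si](C(C)C)(C(C)C)C(C)C)cc1OC)N1[C@H](Cc2ccccc2)COC1=O | intermediate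
10 | syringaldehyde | COc1cc(C=O)cc(OC)c1O | starting material
11 | 3,5-dimethoxy-4-(methoxymethoxy)benzaldehyde | COCOc1c(OC)cc(C=O)cc1OC | intermediate
12 | Z dibutylboron enolate of imide 9 | CCCCB(CCCC)O/C(=C\Oc1cc(Br)c(CO[Si](C(C)C)(C(C)C)C(C)C)cc1OC)N1[C@H](Cc2ccccc2)COC1=O | intermediate (not isolated)
13 | dibutylboron aldolate of 14 | COc1cc([C@H](OB(CCCC)CCCC)[C@@H](Oc2cc(Br)c(CO[Si](C(C)C)(C(C)C)C(C)C)cc2OC)C(=O)N2[C@H](Cc3ccccc3)COC2=O)cc(OC)c1OCOC | intermediate (not isolated)
14 | (4R)-4-benzyl-3-{(2R,3S)-2-[5-bromo-2-methoxy-4-({[tri(propan-2-yl)silyl]oxy}methyl)phenoxy]-3-[3,5-dimethoxy-4-(methoxymethoxy)phenyl]-3-hydroxypropanoyl}-1,3-oxazolidin-2-one | COc1cc([C@H](O)[C@@H](Oc2cc(Br)c(CO[Si](C(C)C)(C(C)C)C(C)C)cc2OC)C(=O)N2[C@H](Cc3ccccc3)COC2=O)cc(OC)c1OCOC | intermediate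
15 | (1S,2S)-2-[5-bromo-2-methoxy-4-({[tri(propan-2-yl)silyl]oxy}methyl)phenoxy]-1-[3,5-dimethoxy-4-(methoxymethoxy)phenyl]propane-1,3-diol | COc1cc([C@H](O)[C@@H](Oc2cc(Br)c(CO[Si](C(C)C)(C(C)C)C(C)C)cc2OC)CO)cc(OC)c1OCOC | intermediate
16 | (1S,2S)-2-[5-bromo-2-methoxy-4-({[tri(propan-2-yl)silyl]oxy}methyl)phenoxy]-1-[3,5-dimethoxy-4-(methoxymethoxy)phenyl]-3-{[tri(propan-2-yl)silyl]oxy}propan-1-ol | COc1cc([C@H](O)[C@@H](Oc2cc(Br)c(CO[Si](C(C)C)(C(C)C)C(C)C)cc2OC)CO[Si](C(C)C)(C(C)C)C(C)C)cc(OC)c1OCOC | intermediate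
17 | C8a-lithiated lithium alkoxide of 16 | COc1cc([C@H](O[Li])[C@@H](Oc2c([Li])c(Br)c(CO[Si](C(C)C)(C(C)C)C(C)C)cc2OC)CO[Si](C(C)C)(C(C)C)C(C)C)cc(OC)c1OCOC | intermediate (not isolated)
18 | lithium alkoxide of the C8–C8a aryne | COc1cc([C@H](O[Li])[C@@H](OC2=C(OC)C=C(CO[Si](C(C)C)(C(C)C)C(C)C)C#C2)CO[Si](C(C)C)(C(C)C)C(C)C)cc(OC)c1OCOC | intermediate (not isolated)
19 | C8-lithiated benzodioxane | COc1cc([C@@H]2Oc3c([Li])c(CO[Si](C(C)C)(C(C)C)C(C)C)cc(OC)c3O[C@H]2CO[Si](C(C)C)(C(C)C)C(C)C)cc(OC)c1OCOC | intermediate (not isolated)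
20 | (2S,3S)-2-[3,5-dimethoxy-4-(methoxymethoxy)phenyl]-5-methoxy-3,7-bis({[tri(propan-2-yl)silyl]oxy}methyl)-2,3-dihydro-1,4-benzodioxine | COc1cc([C@@H]2Oc3cc(CO[Si](C(C)C)(C(C)C)C(C)C)cc(OC)c3O[C@H]2CO[Si](C(C)C)(C(C)C)C(C)C)cc(OC)c1OCOC | intermediate
21 | [(2S,3S)-2-[3,5-dimethoxy-4-(methoxymethoxy)phenyl]-5-methoxy-2,3-dihydro-1,4-benzodioxine-3,7-diyl]dimethanol | COc1cc([C@@H]2Oc3cc(CO)cc(OC)c3O[C@H]2CO)cc(OC)c1OCOC | intermediate
22 | (2S,3S)-2-[3,5-dimethoxy-4-(methoxymethoxy)phenyl]-3-(hydroxymethyl)-5-methoxy-2,3-dihydro-1,4-benzodioxine-7-carbaldehyde | COc1cc([C@@H]2Oc3cc(C=O)cc(OC)c3O[C@H]2CO)cc(OC)c1OCOC | intermediate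
23 | methyl (triphenylphosphoranylidene)acetate | COC(=O)C=P(c1ccccc1)(c1ccccc1)c1ccccc1 | starting material
24 | methyl (E)-3-[(2S,3S)-2-[3,5-dimethoxy-4-(methoxymethoxy)phenyl]-3-(hydroxymethyl)-5-methoxy-2,3-dihydro-1,4-benzodioxin-7-yl]prop-2-enoate | COc1cc([C@@H]2Oc3cc(/C=C/C(=O)OC)cc(OC)c3O[C@H]2CO)cc(OC)c1OCOC | intermediate
25 | methyl (E)-3-[(2S,3S)-2-(4-hydroxy-3,5-dimethoxyphenyl)-3-(hydroxymethyl)-5-methoxy-2,3-dihydro-1,4-benzodioxin-7-yl]prop-2-enoate | COc1cc([C@@H]2Oc3cc(/C=C/C(=O)OC)cc(OC)c3O[C@H]2CO)cc(OC)c1O | intermediate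
26 | 4-[(2S,3S)-3-(hydroxymethyl)-7-[(E)-3-hydroxyprop-1-enyl]-5-methoxy-2,3-dihydro-1,4-benzodioxin-2-yl]-2,6-dimethoxyphenol | COc1cc([C@@H]2Oc3cc(/C=C/CO)cc(OC)c3O[C@H]2CO)cc(OC)c1O | target

**Step count**

Total: 15 steps. Longest linear sequence: 14 steps (steps 1–5 and 7–15, from 1 to 26); step 6 is a one-step side branch.

**Steps most likely to fail**

Step 10. The aryne may be captured by the amide base or by a second molecule before the tethered alkoxide adds, or the lithiated bromide may be diverted by proton transfer or halogen migration before LiBr is lost. The fallback sets out from 16 and comes back to the route at 19 and so 20. The same C8a lithiation is run with lithium 2,2,6,6-tetramethylpiperidide in THF at −78 °C but is quenched cold with I2, which should give (1S,2S)-2-[3-bromo-2-iodo-6-methoxy-4-({[tri(propan-2-yl)silyl]oxy}methyl)phenoxy]-1-[3,5-dimethoxy-4-(methoxymethoxy)phenyl]-3-{[tri(propan-2-yl)silyl]oxy}propan-1-ol F1. An intramolecular Ullmann-type C–O coupling at the C8a–I bond (CuI, 1,10-phenanthroline, Cs2CO3, toluene, 100 °C) should then close the ring to (2S,3S)-8-bromo-2-[3,5-dimethoxy-4-(methoxymethoxy)phenyl]-5-methoxy-3,7-bis({[tri(propan-2-yl)silyl]oxy}methyl)-2,3-dihydro-1,4-benzodioxine F2; the bromine on C8 is out of reach of the tether and less reactive than iodine. Bromine–lithium exchange with t-BuLi in THF at −78 °C gives the aryllithium 19, which is protonated with methanol to 20.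

Step 7. Facial or syn/anti control may be poor for the aryloxy-substituted enolate, or the aldolate of the electron-rich aldehyde may equilibrate by retro-aldol, either of which erodes the threo relationship. The fallback sets out from 5 and 11 and comes back at 15; it replaces auxiliary control by catalyst control with dynamic kinetic resolution. The lithium enolate of 5 (LiN(SiMe3)2, THF, −78 °C) is added to 11 to give methyl 2-[5-bromo-2-methoxy-4-({[tri(propan-2-yl)silyl]oxy}methyl)phenoxy]-3-[3,5-dimethoxy-4-(methoxymethoxy)phenyl]-3-hydroxypropanoate F3 as a stereoisomer mixture. Dess–Martin oxidation (NaHCO3, CH2Cl2) gives the configurationally labile β-keto ester methyl 2-[5-bromo-2-methoxy-4-({[tri(propan-2-yl)silyl]oxy}methyl)phenoxy]-3-[3,5-dimethoxy-4-(methoxymethoxy)phenyl]-3-oxopropanoate F4. Asymmetric transfer hydrogenation with dynamic kinetic resolution (RuCl(p-cymene)[(R,R)-TsDPEN], HCO2H/Et3N, CH2Cl2, 30 °C) is a reaction type known to favour syn α-alkoxy β-hydroxy esters. With the catalyst antipode chosen to deliver the (S)-carbinol, it should give methyl (2R,3S)-2-[5-bromo-2-methoxy-4-({[tri(propan-2-yl)silyl]oxy}methyl)phenoxy]-3-[3,5-dimethoxy-4-(methoxymethoxy)phenyl]-3-hydroxypropanoate F5. LiBH4 reduction of the ester then gives diol 15.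

Step 14. Once the para phenol is free, acid may ionise the benzylic C2–O1 bond, leading to ring opening, capture by methanol or epimerisation at C2. The fallback sets out from 24 and comes back at 25; it replaces acidolysis by a buffered trans-silylation. Treatment with TMSOTf and 2,2'-bipyridyl in CH2Cl2 at 0 °C should convert the aryl MOM ether directly into the aryl silyl ether and silylate the primary alcohol as well, giving methyl (E)-3-[(2S,3S)-2-{3,5-dimethoxy-4-[(trimethylsilyl)oxy]phenyl}-5-methoxy-3-{[(trimethylsilyl)oxy]methyl}-2,3-dihydro-1,4-benzodioxin-7-yl]prop-2-enoate F6. Both labile silyl ethers are then hydrolysed with water in THF at neutral pH to give 25.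

Further compounds
F1 | step 10 | (1S,2S)-2-[3-bromo-2-iodo-6-methoxy-4-({[tri(propan-2-yl)silyl]oxy}methyl)phenoxy]-1-[3,5-dimethoxy-4-(methoxymethoxy)phenyl]-3-{[tri(propan-2-yl)silyl]oxy}propan-1-ol | COc1cc([C@H](O)[C@@H](Oc2c(I)c(Br)c(CO[Si](C(C)C)(C(C)C)C(C)C)cc2OC)CO[Si](C(C)C)(C(C)C)C(C)C)cc(OC)c1OCOC
F2 | step 10 | (2S,3S)-8-bromo-2-[3,5-dimethoxy-4-(methoxymethoxy)phenyl]-5-methoxy-3,7-bis({[tri(propan-2-yl)silyl]oxy}methyl)-2,3-dihydro-1,4-benzodioxine | COc1cc([C@@H]2Oc3c(Br)c(CO[Si](C(C)C)(C(C)C)C(C)C)cc(OC)c3O[C@H]2CO[Si](C(C)C)(C(C)C)C(C)C)cc(OC)c1OCOC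
F3 | step 7 | methyl 2-[5-bromo-2-methoxy-4-({[tri(propan-2-yl)silyl]oxy}methyl)phenoxy]-3-[3,5-dimethoxy-4-(methoxymethoxy)phenyl]-3-hydroxypropanoate (stereoisomer mixture) | COC(=O)C(Oc1cc(Br)c(CO[Si](C(C)C)(C(C)C)C(C)C)cc1OC)C(O)c1cc(OC)c(OCOC)c(OC)c1
F4 | step 7 | methyl 2-[5-bromo-2-methoxy-4-({[tri(propan-2-yl)silyl]oxy}methyl)phenoxy]-3-[3,5-dimethoxy-4-(methoxymethoxy)phenyl]-3-oxopropanoate (racemic) | COC(=O)C(Oc1cc(Br)c(CO[Si](C(C)C)(C(C)C)C(C)C)cc1OC)C(=O)c1cc(OC)c(OCOC)c(OC)c1
F5 | step 7 | methyl (2R,3S)-2-[5-bromo-2-methoxy-4-({[tri(propan-2-yl)silyl]oxy}methyl)phenoxy]-3-[3,5-dimethoxy-4-(methoxymethoxy)phenyl]-3-hydroxypropanoate | COc1cc([C@H](O)[C@@H](Oc2cc(Br)c(CO[Si](C(C)C)(C(C)C)C(C)C)cc2OC)C(=O)OC)cc(OC)c1OCOC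
F6 | step 14 | methyl (E)-3-[(2S,3S)-2-{3,5-dimethoxy-4-[(trimethylsilyl)oxy]phenyl}-5-methoxy-3-{[(trimethylsilyl)oxy]methyl}-2,3-dihydro-1,4-benzodioxin-7-yl]prop-2-enoate | COc1cc([C@@H]2Oc3cc(/C=C/C(=O)OC)cc(OC)c3O[C@H]2CO[Si](C)(C)C)cc(OC)c1O[Si](C)(C)C
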